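Watch Q rather than J when you repeat this flask, and choose the charge by what Q shows at the end.

| setting | east | north-west | Monday's | Saturday's | Sunday's |
|---|---|---|---|---|---|
| J | 0.30 M | 1.8 M | 0.50 M | 1.0 M | 2.0 M |
| remark | run made earlier | run made earlier |  |  |  |
| time |  |  | 12 min | 12 min | 12 min |

| run | time / min | Q / % | J / % |
|---|---|---|---|
| east | 0.667 | 18 | 74 |
| east | 1.00 | 22 | 62 |
| east | 1.50 | 20 | 50 |
| east | 2.50 | 14 | 29 |
| east | 4.00 | 12 | 19 |
| east | 6.00 | 9 | 7 |
| east | 8.00 | 6 | 4 |
| north-west | 0.667 | 11 | 73 |
| north-west | 1.00 | 8 | 62 |
| north-west | 1.50 | 9 | 48 |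
| north-west | 2.50 | 6 | 34 |
| north-west | 4.00 | 5 | 16 |
| north-west | 6.00 | 3 | 6 |
| north-west | 8.00 | 4 | 2 |

(each reading ± 1.5 percentage points)

- the earlier runs were read with a standard deviation of 1.5 percentage points
- on the list of suspects stand: J <-> Q + Z; Q -> D; Q + Z -> L
- "hardly changes" means that all values lie within two and a half points (for a concentration: within two and a half percent of the largest)

- [Q] at the end for Monday's, Saturday's, Sunday's, in this order
- the shape of the row from first to last (rises all the way / falls all the way / rises, then falls / hardly changes / falls, then rises)

The suspects are J ⇌ Q + Z, Q → D and Q + Z → L. I follow one molecule: J gives a Q and a Z, and that Q then stands at a fork. J first. From 0.667 min to 6.00 min the north-west readings give a loss of J of 0.469 min⁻¹, and the east readings about the same 0.442 min⁻¹, so I read the loss as first order. On that reading, I reckon 0.360% of the charge stands as J at 12 min.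

Q is the harder part. At 1.50 min the north-west run holds 9% of its charge as Q, less than the 20% of the east run, which suits a removal by Q + Z. So I assume supply equal to removal, a quasi-steady state. Over the north-west readings from 1.00 min to 2.50 min, the rate of J's loss divided by Q times Z, with Z taken equal to Q, reads 21.3 M⁻¹ min⁻¹. This is the exit constant, and it carries the scatter of those readings. My balance level of Q at 12 min is then the square root of the rate constant times my J at that time over the exit constant:

| Flask | My balance level | Forecast |
|---|---|---|
| Monday's | 0.00631 M | 0.011 M |
| Saturday's | 0.00893 M | 0.013 M |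
| Sunday's | 0.0126 M | 0.017 M |

My levels lie lower than the forecast's in each flask, though both give the shape rises all the way. The forecast reads: “Q rises modestly with charge.” So I charge Sunday's 2.0 M next, for the highest balance level of Q.

Monday's, Saturday's and Sunday's flasks give 0.00516 M, 0.00619 M and 0.00766 M of Q at the end: rises all the way.

    J ⇌ Q + Z (K = 0.610 M, k = 0.00788 s⁻¹)
    Q → D (k = 7.13 × 10⁻⁴ s⁻¹)
    Q + Z → L (k = 0.328 M⁻¹ s⁻¹)

In Monday's flask at 12.0 min, Z stands at 0.0223 M, more than Q. The rate constant times the J found there, over the exit constant times that Z, gives a balance level of 0.00230 M, less than the Q found, and in Monday's flask Q is being made at 0.406 of the rate at which it is used up, each step taken net, less than unity. In Sunday's flask, with Z at 0.0413 M, the same constant gives 0.00475 M, less than the 0.00766 M of Q found.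

(All runs come from a simulation for substances that don't exist, noise included.)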